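**Plan**

- Retrosynthesis: the two MOM ethers are cut last. Then O1–C2 and C4–C3 of the pyranone (ring B) are cut together, leaving a salicylaldehyde on ring A and but-2-yne. Then follow the C6–prenyl bond, the formyl carbon and the aryl–C bond of the hexanoate chain.
- Enabling feature: O1 and the C4 carbonyl carbon are ortho substituents of ring A (a salicyloyl unit), and C2 and C3 each carry one methyl, so C2–C3 with both methyls is but-2-yne. The phenol O–H first steers rhodium into the formyl C–H bond and then closes ring B.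
- Forward: phloroglucinol gives a bis-MOM phenol. Friedel–Crafts addition to (E)-hex-2-enal joins the chain and builds a temporary lactol/lactone ring on the oxygen that becomes O1, which tells it apart from the other two. Lactone opening with ortho-formylation, iodination and Stille prenylation fill ring A; ring B is then closed and the MOM groups removed.
- Stereochemistry: the side-chain centre (R) comes from iminium catalysis with (S)-diphenylprolinol silyl ether. C2 (R) and C3 (S), cis, come from the (−)-quinine-controlled oxa-Michael addition and kinetic protonation in the key step.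

Key step: step 7

Assumption: (−)-quinine is taken to induce the (2R) sense it shows with closely related o-tigloylphenols; the remote side-chain centre is not expected to change this.

**Route**

Step 1
Reactants: 1 benzene-1,3,5-triol (phloroglucinol)
Product: 2 3,5-bis(methoxymethoxy)phenol
Conditions: MOMCl (2.0 equiv), i-Pr2NEt (2.2 equiv), DMF, 0 °C → rt
Reagents that add atoms: chloromethyl methyl ether, COCCl
Why: O-alkylation of the phenoxide (Williamson-type) with two equivalents should centre the statistical mixture on the bis-ether, and the mono- and tris-ethers are separable and recyclable; no stereocentre is formed.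

Step 2
Reactants: 2 3,5-bis(methoxymethoxy)phenol; 3 (E)-hex-2-enal
Product: 4 (4R)-5,7-bis(methoxymethoxy)-4-propyl-3,4-dihydro-2H-chromen-2-ol (both C2 epimers)
Conditions: (S)-α,α-diphenylprolinol trimethylsilyl ether (20 mol %), PhCO2H (20 mol %), toluene, 0 °C → rt
Reagents that add atoms: none
Why: In this iminium-catalysed Friedel–Crafts alkylation/hemiacetalisation the CPh2OSiMe3 group shields one face of the (E)-iminium ion, so either of the two equivalent ortho carbons of the phenol adds to the opposite face of Cβ and sets the (R) centre, and the phenol O–H then closes the lactol and so marks the future O1.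

Step 3
Reactants: 4 (4R)-5,7-bis(methoxymethoxy)-4-propyl-3,4-dihydro-2H-chromen-2-ol
Product: 5 (4R)-5,7-bis(methoxymethoxy)-4-propyl-3,4-dihydro-2H-chromen-2-one
Conditions: Dess–Martin periodinane (1.3 equiv), CH2Cl2, 0 °C → rt
Reagents that add atoms: none
Why: Dess–Martin oxidation of a lactol to the lactone is routine and should leave the MOM ethers and the non-acidic benzylic stereocentre untouched.

Step 4
Reactants: 5 (4R)-5,7-bis(methoxymethoxy)-4-propyl-3,4-dihydro-2H-chromen-2-one
Product: 7 methyl (3R)-3-[3-formyl-2-hydroxy-4,6-bis(methoxymethoxy)phenyl]hexanoate, via ring-opened hydroxy ester 6 (not isolated)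
Conditions: Mg(OMe)2 (2.0 equiv), MeOH/toluene, rt; then (CH2O)n (5 equiv), toluene, 90 °C; 1 M HCl, 0 °C work-up
Reagents that add atoms: magnesium methoxide Mg(OCH3)2, CO[Mg]OC; formaldehyde (as paraformaldehyde), C=O
Why: Methoxide opens the aryl ester to the magnesium phenoxide of 6, and magnesium-templated ortho-formylation (hydroxymethylation, then Oppenauer-type hydride transfer to a second formaldehyde) can occur only at the one free ortho position, after which the chelated salicylaldehyde phenoxide is too poor a nucleophile to re-close the lactone.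

Step 5
Reactants: 7 methyl (3R)-3-[3-formyl-2-hydroxy-4,6-bis(methoxymethoxy)phenyl]hexanoate
Product: 8 methyl (3R)-3-[3-formyl-2-hydroxy-5-iodo-4,6-bis(methoxymethoxy)phenyl]hexanoate
Conditions: NIS (1.1 equiv), MeCN, 0 °C → rt, dark
Reagents that add atoms: N-iodosuccinimide, O=C1CCC(=O)N1I
Why: Electrophilic aromatic iodination has only one ring C–H left to attack, and that position is para to the free OH and ortho to both MOM ethers.

Step 6
Reactants: 8 methyl (3R)-3-[3-formyl-2-hydroxy-5-iodo-4,6-bis(methoxymethoxy)phenyl]hexanoate; 9 tributyl(3-methylbut-2-en-1-yl)stannane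
Product: 10 methyl (3R)-3-[3-formyl-2-hydroxy-4,6-bis(methoxymethoxy)-5-(3-methylbut-2-en-1-yl)phenyl]hexanoate
Conditions: Pd(PPh3)4 (5 mol %), DMF, 90 °C
Reagents that add atoms: none
Why: In this Stille coupling, oxidative addition of zerovalent palladium into the C–I bond, transmetalation from tin and reductive elimination at the unsubstituted allyl terminus (the di-ortho-substituted aryl group disfavours a quaternary centre) should give the linear prenyl arene and leave aldehyde, phenol and ester alone.

Step 7
Reactants: 10 methyl (3R)-3-[3-formyl-2-hydroxy-4,6-bis(methoxymethoxy)-5-(3-methylbut-2-en-1-yl)phenyl]hexanoate; 11 but-2-yne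
Product: 13 methyl (3R)-3-[(2R,3S)-5,7-bis(methoxymethoxy)-2,3-dimethyl-6-(3-methylbut-2-en-1-yl)-4-oxo-3,4-dihydro-2H-chromen-8-yl]hexanoate, via (E)-enone 12 (not isolated)
Conditions: [RhCl(cod)]2 (2.5 mol %), dppf [Fe(C5H4PPh2)2] (5 mol %), Na2CO3 (5 mol %), but-2-yne (5 equiv), PhCl, 80 °C, sealed tube; then (−)-quinine (0.2 equiv), PhCl, 15 °C
Reagents that add atoms: none
Why: Phenoxide-assisted oxidative addition of monovalent rhodium into the formyl C–H bond gives a five-membered acyl(hydrido)rhodium chelate (trivalent rhodium) that adds syn across but-2-yne, and C–C reductive elimination forges C4–C3 and releases (E)-enone 12; quinine then acts as a bifunctional base (quinuclidine N on the phenol O–H, C9–OH on the enone carbonyl) for oxa-Michael addition of O1 to Cβ (O1–C2) followed by protonation at C3. The closest known reaction types are the rhodium-catalysed salicylaldehyde–alkyne hydroacylation/oxa-Michael tandem to 2,3-disubstituted chroman-4-ones and the cinchona-alkaloid-catalysed cyclisation of o-tigloylphenols to cis-2,3-dimethylchroman-4-ones. Ring B closes by a 6-endo-trig oxa-Michael addition. C2 (R) is set by the quinine-bound ion pair, which exposes one face of the enone to the phenoxide, and C3 (S) by kinetic protonation of the resulting enol on the face anti to the C2 methyl group, which gives the cis isomer. The step needs regioselectivity between the two ortho oxygens (the oxygen at C4 of the arene is a MOM ether, so only the phenol next to the side chain is free), chemoselectivity for the alkyne over the trisubstituted prenyl alkene (alkyne insertion into Rh–H is far faster), E geometry (syn addition) and survival of the kinetic cis product (weak amine base, low temperature, no alkoxide). The remote side-chain centre is not expected to override catalyst control.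

Step 8
Reactants: 13 methyl (3R)-3-[(2R,3S)-5,7-bis(methoxymethoxy)-2,3-dimethyl-6-(3-methylbut-2-en-1-yl)-4-oxo-3,4-dihydro-2H-chromen-8-yl]hexanoate
Product: 14 methyl (3R)-3-[(2R,3S)-5,7-dihydroxy-2,3-dimethyl-6-(3-methylbut-2-en-1-yl)-4-oxo-3,4-dihydro-2H-chromen-8-yl]hexanoate (target)
Conditions: HCl (1.25 M in MeOH), 25 °C; NaHCO3 quench before concentration
Reagents that add atoms: none
Why: Acid-catalysed transacetalisation in methanol removes both MOM ethers as dimethoxymethane and keeps the chain as the open methyl ester, while these mild non-basic conditions should avoid enolisation at C3, retro-oxa-Michael opening and cyclisation of the prenyl group onto a phenol.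

**Compound list**

1 | benzene-1,3,5-triol (phloroglucinol) | Oc1cc(O)cc(O)c1 | starting material
2 | 3,5-bis(methoxymethoxy)phenol | COCOc1cc(O)cc(OCOC)c1 | intermediate
3 | (E)-hex-2-enal | CCC/C=C/C=O | starting material
4 | (4R)-5,7-bis(methoxymethoxy)-4-propyl-3,4-dihydro-2H-chromen-2-ol (both C2 epimers) | CCC[C@@H]1CC(O)Oc2cc(OCOC)cc(OCOC)c21 | intermediate
5 | (4R)-5,7-bis(methoxymethoxy)-4-propyl-3,4-dihydro-2H-chromen-2-one | CCC[C@@H]1CC(=O)Oc2cc(OCOC)cc(OCOC)c21 | intermediate
6 | methyl (3R)-3-[2-hydroxy-4,6-bis(methoxymethoxy)phenyl]hexanoate (not isolated) | CCC[C@H](CC(=O)OC)c1c(O)cc(OCOC)cc1OCOC | intermediate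
7 | methyl (3R)-3-[3-formyl-2-hydroxy-4,6-bis(methoxymethoxy)phenyl]hexanoate | CCC[C@H](CC(=O)OC)c1c(O)c(C=O)c(OCOC)cc1OCOC | intermediate
8 | methyl (3R)-3-[3-formyl-2-hydroxy-5-iodo-4,6-bis(methoxymethoxy)phenyl]hexanoate | CCC[C@H](CC(=O)OC)c1c(O)c(C=O)c(OCOC)c(I)c1OCOC | intermediate
9 | tributyl(3-methylbut-2-en-1-yl)stannane | CCCC[Sn](CCCC)(CCCC)CC=C(C)C | starting material
10 | methyl (3R)-3-[3-formyl-2-hydroxy-4,6-bis(methoxymethoxy)-5-(3-methylbut-2-en-1-yl)phenyl]hexanoate | CCC[C@H](CC(=O)OC)c1c(O)c(C=O)c(OCOC)c(CC=C(C)C)c1OCOC | intermediate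
11 | but-2-yne | CC#CC | starting material
12 | methyl (3R)-3-[2-hydroxy-4,6-bis(methoxymethoxy)-3-[(2E)-2-methylbut-2-enoyl]-5-(3-methylbut-2-en-1-yl)phenyl]hexanoate (not isolated) | CCC[C@H](CC(=O)OC)c1c(O)c(C(=O)/C(C)=C/C)c(OCOC)c(CC=C(C)C)c1OCOC | intermediate
13 | methyl (3R)-3-[(2R,3S)-5,7-bis(methoxymethoxy)-2,3-dimethyl-6-(3-methylbut-2-en-1-yl)-4-oxo-3,4-dihydro-2H-chromen-8-yl]hexanoate | CCC[C@H](CC(=O)OC)c1c(OCOC)c(CC=C(C)C)c(OCOC)c2c1O[C@H](C)[C@H](C)C2=O | intermediate
14 | methyl (3R)-3-[(2R,3S)-5,7-dihydroxy-2,3-dimethyl-6-(3-methylbut-2-en-1-yl)-4-oxo-3,4-dihydro-2H-chromen-8-yl]hexanoate | CCC[C@H](CC(=O)OC)c1c(O)c(CC=C(C)C)c(O)c2c1O[C@H](C)[C@H](C)C2=O | target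

**Step count and risks**

Total step count: 8. Longest linear sequence: 8 steps (from phloroglucinol).

Steps most likely to fail:

1. Step 7. The C–H activation may be sluggish at a formyl group flanked on both sides, or the cinchona step may lose cis- and enantioselectivity when it runs in the presence of the rhodium–phosphine residues. The fallback sets out from 10 and separates the two events. Nozaki–Hiyama–Kishi addition of (E)-2-bromobut-2-ene (CrCl2, NiCl2 cat., DMF) to the aldehyde should give the allylic alcohol methyl (3R)-3-[2-hydroxy-3-[(2E)-1-hydroxy-2-methylbut-2-en-1-yl]-4,6-bis(methoxymethoxy)-5-(3-methylbut-2-en-1-yl)phenyl]hexanoate F1 (both carbinol epimers). MnO2 in CH2Cl2 oxidises it to enone 12, which is now isolated and purified. Enone 12 is then cyclised alone with (−)-quinine in PhCl at 15 °C to 13, where the route is rejoined.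

2. Step 4. The phenoxide may re-close the lactone onto the methyl ester faster than it is formylated once methanol is removed. The fallback sets out from 5 and takes the electrophile away. LiOH in THF/H2O gives, as its dilithium salt and without acidification, (3R)-3-[2-hydroxy-4,6-bis(methoxymethoxy)phenyl]hexanoic acid F2. Ortho-formylation of this carboxylate phenoxide (MgCl2, Et3N, (CH2O)n, MeCN, reflux) gives (3R)-3-[3-formyl-2-hydroxy-4,6-bis(methoxymethoxy)phenyl]hexanoic acid F3. Selective carboxylate methylation (MeI, KHCO3, DMF) returns to 7.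

3. Step 6. Oxidative addition and transmetalation may be slow at an iodide flanked by two MOM ethers, coupling may occur at the γ-terminus to give the reverse-prenyl isomer, or the stannane may allylate the aldehyde. The fallback sets out from 2 and installs the prenyl group by directed metalation before the chain.
   - i-Pr3SiCl/imidazole (DMF) gives [3,5-bis(methoxymethoxy)phenoxy]tri(propan-2-yl)silane F4.
   - Lithiation between the two MOM ethers (n-BuLi, TMEDA, THF, 0 °C) and quenching with 1-bromo-3-methylbut-2-ene gives [3,5-bis(methoxymethoxy)-4-(3-methylbut-2-en-1-yl)phenoxy]tri(propan-2-yl)silane F5.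
   - Bu4NF (THF) gives 3,5-bis(methoxymethoxy)-4-(3-methylbut-2-en-1-yl)phenol F6.
   - The conditions of steps 2 and 3 then give the lactol (4R)-5,7-bis(methoxymethoxy)-6-(3-methylbut-2-en-1-yl)-4-propyl-3,4-dihydro-2H-chromen-2-ol F7 and the lactone (4R)-5,7-bis(methoxymethoxy)-6-(3-methylbut-2-en-1-yl)-4-propyl-3,4-dihydro-2H-chromen-2-one F8.
   - The conditions of step 4 lead, through the unisolated methyl (3R)-3-[6-hydroxy-2,4-bis(methoxymethoxy)-3-(3-methylbut-2-en-1-yl)phenyl]hexanoate F9, to 10, where the route is rejoined. Steps 5 and 6 fall away.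

Further compounds
F1 | step 7 | methyl (3R)-3-[2-hydroxy-3-[(2E)-1-hydroxy-2-methylbut-2-en-1-yl]-4,6-bis(methoxymethoxy)-5-(3-methylbut-2-en-1-yl)phenyl]hexanoate | CCC[C@H](CC(=O)OC)c1c(O)c(C(O)/C(C)=C/C)c(OCOC)c(CC=C(C)C)c1OCOC
F2 | step 4 | (3R)-3-[2-hydroxy-4,6-bis(methoxymethoxy)phenyl]hexanoic acid | CCC[C@H](CC(=O)O)c1c(O)cc(OCOC)cc1OCOC
F3 | step 4 | (3R)-3-[3-formyl-2-hydroxy-4,6-bis(methoxymethoxy)phenyl]hexanoic acid | CCC[C@H](CC(=O)O)c1c(O)c(C=O)c(OCOC)cc1OCOC
F4 | step 6 | [3,5-bis(methoxymethoxy)phenoxy]tri(propan-2-yl)silane | COCOc1cc(O[Si](C(C)C)(C(C)C)C(C)C)cc(OCOC)c1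
F5 | step 6 | [3,5-bis(methoxymethoxy)-4-(3-methylbut-2-en-1-yl)phenoxy]tri(propan-2-yl)silane | COCOc1cc(O[Si](C(C)C)(C(C)C)C(C)C)cc(OCOC)c1CC=C(C)C
F6 | step 6 | 3,5-bis(methoxymethoxy)-4-(3-methylbut-2-en-1-yl)phenol | COCOc1cc(O)cc(OCOC)c1CC=C(C)C
F7 | step 6 | (4R)-5,7-bis(methoxymethoxy)-6-(3-methylbut-2-en-1-yl)-4-propyl-3,4-dihydro-2H-chromen-2-ol | CCC[C@@H]1CC(O)Oc2cc(OCOC)c(CC=C(C)C)c(OCOC)c21
F8 | step 6 | (4R)-5,7-bis(methoxymethoxy)-6-(3-methylbut-2-en-1-yl)-4-propyl-3,4-dihydro-2H-chromen-2-one | CCC[C@@H]1CC(=O)Oc2cc(OCOC)c(CC=C(C)C)c(OCOC)c21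
F9 | step 6 | methyl (3R)-3-[6-hydroxy-2,4-bis(methoxymethoxy)-3-(3-methylbut-2-en-1-yl)phenyl]hexanoate | CCC[C@H](CC(=O)OC)c1c(O)cc(OCOC)c(CC=C(C)C)c1OCOC
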